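Everything rests on disconnecting the C4–C4a bond, which joins the ring C ketone to ring A. C4a is ortho to C8a, the carbon bearing the ether oxygen O1, so a carbanion placed at C4a of an open-chain aryl ether reaches the C4 acyl carbon through a six-membered transition state. Bromine–lithium exchange followed by intramolecular attack on an N-methoxy-N-methyl amide therefore makes the aryl ketone and closes ring C in one operation, without touching C2 or C3. The cyclisation substrate is a (2R,3R)-3-aryloxy-2-silyloxy-3-arylpropanamide already carrying both prenyl groups; it is assembled by stereospecific opening of a trans-glycidic amide with a 2-bromo-6-prenylphenol.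

Key step: step 11

Remark: prenyl = 3-methylbut-2-en-1-yl; MOM = methoxymethyl; TBS = tert-butyldimethylsilyl.

Assumption: the samarium–BINOL peroxide catalyst is taken to show the same facial sense with the enamide as with enones [(R)-ligand giving the (αS,βR) series], so (S)-BINOL is written for the (2R,3S) epoxide; should the sense prove opposite, the (R)-ligand is used and nothing else changes.

**Ring B and the epoxide**

Step 1
Reactants: 1 4-hydroxybenzaldehyde; 2 1-bromo-3-methylbut-2-ene (prenyl bromide)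
Product: 3 4-hydroxy-3-(3-methylbut-2-en-1-yl)benzaldehyde
Conditions: KOH, H2O, rt
Reagents that add atoms: none
Why: In water the potassium phenoxide is alkylated at carbon by the allylic bromide (direct ortho C-prenylation of an ambident phenoxide), the para position being blocked by the formyl group; the O-prenyl ether is the expected competitor and is removed by chromatography.

Step 2
Reactants: 3 4-hydroxy-3-(3-methylbut-2-en-1-yl)benzaldehyde
Product: 4 4-(methoxymethoxy)-3-(3-methylbut-2-en-1-yl)benzaldehyde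
Conditions: MOMCl, i-Pr2NEt, CH2Cl2, 0 °C → rt
Reagents that add atoms: chloromethyl methyl ether (MOMCl), COCCl
Why: Williamson-type acetalisation of the phenol (MOM protection) proceeds under amine base without affecting the aldehyde or the alkene.

Step 3
Reactants: 4 4-(methoxymethoxy)-3-(3-methylbut-2-en-1-yl)benzaldehyde; 5 diethyl {2-[methoxy(methyl)amino]-2-oxoethyl}phosphonate
Product: 6 (E)-N-methoxy-3-[4-(methoxymethoxy)-3-(3-methylbut-2-en-1-yl)phenyl]-N-methylprop-2-enamide
Conditions: NaH, THF, 0 °C → rt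
Reagents that add atoms: none
Why: Horner–Wadsworth–Emmons olefination with the stabilised phosphonoacetamide anion should give the E-alkene, as is usual for stabilised phosphonates and aromatic aldehydes.

Step 4
Reactants: 6 (E)-N-methoxy-3-[4-(methoxymethoxy)-3-(3-methylbut-2-en-1-yl)phenyl]-N-methylprop-2-enamide
Product: 7 (2R,3S)-N-methoxy-3-[4-(methoxymethoxy)-3-(3-methylbut-2-en-1-yl)phenyl]-N-methyloxirane-2-carboxamide
Conditions: Sm(O-iPr)3 (10 mol %), (S)-BINOL (10 mol %), Ph3As=O (10 mol %), t-BuOOH (decane), 4 Å MS, THF, rt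
Reagents that add atoms: tert-butyl hydroperoxide, CC(C)(C)OO
Why: Lanthanide–BINOL-catalysed nucleophilic (Weitz–Scheffer-type) epoxidation of an α,β-unsaturated amide: the samarium-bound tert-butylperoxide adds in conjugate fashion only to the electron-poor enamide C=C, leaving the electron-rich prenyl alkene alone, and the chiral Sm–BINOL environment selects the face so that the trans (2R,3S) epoxide should result.

**Ring A phenol**

Step 5
Reactants: 8 4-bromoresorcinol (4-bromobenzene-1,3-diol)
Product: 9 2-bromo-5-(methoxymethoxy)phenol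
Conditions: MOMCl (1.0 equiv), K2CO3, acetone, 0 °C → rt
Reagents that add atoms: chloromethyl methyl ether (MOMCl), COCCl
Why: Regioselective Williamson-type MOM protection: under carbonate base the phenoxide para to bromine is the more nucleophilic and less shielded oxygen, so monoprotection should fall mainly there; the regioisomer and the bis-ether are removed by chromatography.

Step 6
Reactants: 9 2-bromo-5-(methoxymethoxy)phenol; 10 3-chloro-3-methylbut-1-yne
Product: 11 1-bromo-4-(methoxymethoxy)-2-[(2-methylbut-3-yn-2-yl)oxy]benzene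
Conditions: CuCl2·2H2O (1 mol %), DBU, MeCN, 0 °C → rt
Reagents that add atoms: none
Why: Copper-catalysed propargylic etherification: the copper acetylide of the tertiary chloride ionises to a copper allenylidene that the phenoxide captures at the tertiary carbon, a standard entry to aryl 1,1-dimethylpropargyl ethers.

Step 7
Reactants: 11 1-bromo-4-(methoxymethoxy)-2-[(2-methylbut-3-yn-2-yl)oxy]benzene
Product: 12 1-bromo-4-(methoxymethoxy)-2-[(2-methylbut-3-en-2-yl)oxy]benzene
Conditions: H2 (1 atm), Pd/CaCO3 poisoned with Pb(OAc)2, quinoline, EtOAc, rt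
Reagents that add atoms: none
Why: Semihydrogenation of the terminal alkyne over poisoned palladium stops at the alkene, and the aryl bromide should not be hydrogenolysed under these quinoline-moderated conditions.

Step 8
Reactants: 12 1-bromo-4-(methoxymethoxy)-2-[(2-methylbut-3-en-2-yl)oxy]benzene
Product: 14 6-bromo-3-(methoxymethoxy)-2-(3-methylbut-2-en-1-yl)phenol, via Claisen dienone 13 (not isolated)
Conditions: PhNEt2, 130 °C
Reagents that add atoms: none
Why: Aromatic Claisen rearrangement ([3,3]-sigmatropic shift): the tertiary allyl ether delivers its allyl terminus to the only hydrogen-bearing ortho carbon (the other ortho position carries bromine), and tautomerisation of the dienone gives the linear prenyl group between the two oxygens and frees the hydroxyl next to bromine.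

**Coupling, key step and deprotection**

Step 9
Reactants: 14 6-bromo-3-(methoxymethoxy)-2-(3-methylbut-2-en-1-yl)phenol; 7 (2R,3S)-N-methoxy-3-[4-(methoxymethoxy)-3-(3-methylbut-2-en-1-yl)phenyl]-N-methyloxirane-2-carboxamide
Product: 15 (2R,3R)-3-[6-bromo-3-(methoxymethoxy)-2-(3-methylbut-2-en-1-yl)phenoxy]-2-hydroxy-N-methoxy-3-[4-(methoxymethoxy)-3-(3-methylbut-2-en-1-yl)phenyl]-N-methylpropanamide
Conditions: Cs2CO3 (0.2 equiv), DMF, 60 °C
Reagents that add atoms: none
Why: Base-mediated SN2 opening of the trans-glycidic amide at the benzylic C3 by the caesium phenoxide with inversion turns the 3S centre into 3R while C2 is untouched, giving the (2R,3R) hydroxy ether; catalytic base suffices because the alkoxide formed deprotonates the next phenol.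

Step 10
Reactants: 15 (2R,3R)-3-[6-bromo-3-(methoxymethoxy)-2-(3-methylbut-2-en-1-yl)phenoxy]-2-hydroxy-N-methoxy-3-[4-(methoxymethoxy)-3-(3-methylbut-2-en-1-yl)phenyl]-N-methylpropanamide
Product: 16 (2R,3R)-3-[6-bromo-3-(methoxymethoxy)-2-(3-methylbut-2-en-1-yl)phenoxy]-2-[(tert-butyldimethylsilyl)oxy]-N-methoxy-3-[4-(methoxymethoxy)-3-(3-methylbut-2-en-1-yl)phenyl]-N-methylpropanamide
Conditions: TBSOTf, 2,6-lutidine, CH2Cl2, −78 → 0 °C
Reagents that add atoms: tert-butyldimethylsilyl trifluoromethanesulfonate (TBSOTf), CC(C)(C)[Si](C)(C)OS(=O)(=O)C(F)(F)F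
Why: Silylation of the hindered secondary alcohol with the silyl triflate and 2,6-lutidine is fast at low temperature, which spares the aryl MOM ethers, and it removes the only acidic O–H before the organolithium step.

Step 11
Reactants: 16 (2R,3R)-3-[6-bromo-3-(methoxymethoxy)-2-(3-methylbut-2-en-1-yl)phenoxy]-2-[(tert-butyldimethylsilyl)oxy]-N-methoxy-3-[4-(methoxymethoxy)-3-(3-methylbut-2-en-1-yl)phenyl]-N-methylpropanamide
Product: 19 (2R,3R)-3-[(tert-butyldimethylsilyl)oxy]-7-(methoxymethoxy)-2-[4-(methoxymethoxy)-3-(3-methylbut-2-en-1-yl)phenyl]-8-(3-methylbut-2-en-1-yl)chroman-4-one, via aryllithium 17 (not isolated), via tetrahedral lithium alkoxide 18 (not isolated)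
Conditions: t-BuLi (2.1 equiv), THF, −78 °C; then AcOH/THF, −78 °C → rt
Reagents that add atoms: none
Why: Parham cyclisation: tert-butyllithium exchanges the aryl bromide much faster than it deprotonates or adds to the amide (the second equivalent destroys the tert-butyl bromide formed), and the C4a aryllithium attacks the amide carbonyl in a 6-exo-trig closure that forms the C4–C4a bond and ring C. The closest known reaction type is the intramolecular acylation of ortho-lithiated aryl ethers by N-methoxy-N-methyl amides to give chroman-4-ones. No stereocentre is created; C2 and C3 are carried through unchanged, and because the N-methoxy-chelated tetrahedral lithium alkoxide persists until the cold acetic acid quench, the ketone, which could epimerise at C3 or open ring C by β-elimination, never meets a base. The selectivity required is chemoselectivity of exchange over attack on the amide, over deprotonation at the amide α-carbon or the benzylic carbon, and over ortho-lithiation beside the MOM ethers; it is secured by the very fast bromine–lithium exchange at −78 °C, by the absence of any O–H, and by the short tether that should make ring closure faster than proton transfer. The acid-free conditions leave both prenyl groups intact.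

Step 12
Reactants: 19 (2R,3R)-3-[(tert-butyldimethylsilyl)oxy]-7-(methoxymethoxy)-2-[4-(methoxymethoxy)-3-(3-methylbut-2-en-1-yl)phenyl]-8-(3-methylbut-2-en-1-yl)chroman-4-one
Product: 20 3-hydroxyglabrol, (2R,3R)-3,7-dihydroxy-2-[4-hydroxy-3-(3-methylbut-2-en-1-yl)phenyl]-8-(3-methylbut-2-en-1-yl)chroman-4-one
Conditions: HCl (3 M in MeOH), THF, rt → 40 °C
Reagents that add atoms: none
Why: Acid-catalysed methanolysis cleaves both aryl MOM acetals and the secondary silyl ether in one operation (global deprotection) without involving either stereocentre; the mild temperature is chosen to avoid acid-induced cyclisation of the prenyl groups onto the neighbouring phenols.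

**Compound list**

1 | 4-hydroxybenzaldehyde | O=Cc1ccc(O)cc1 | starting material
2 | 1-bromo-3-methylbut-2-ene (prenyl bromide) | CC(C)=CCBr | starting material
3 | 4-hydroxy-3-(3-methylbut-2-en-1-yl)benzaldehyde | CC(C)=CCc1cc(C=O)ccc1O | intermediate
4 | 4-(methoxymethoxy)-3-(3-methylbut-2-en-1-yl)benzaldehyde | COCOc1ccc(C=O)cc1CC=C(C)C | intermediate
5 | diethyl {2-[methoxy(methyl)amino]-2-oxoethyl}phosphonate | CCOP(=O)(CC(=O)N(C)OC)OCC | starting material
6 | (E)-N-methoxy-3-[4-(methoxymethoxy)-3-(3-methylbut-2-en-1-yl)phenyl]-N-methylprop-2-enamide | CON(C)C(=O)/C=C/c1ccc(OCOC)c(CC=C(C)C)c1 | intermediate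
7 | (2R,3S)-N-methoxy-3-[4-(methoxymethoxy)-3-(3-methylbut-2-en-1-yl)phenyl]-N-methyloxirane-2-carboxamide (trans) | CON(C)C(=O)[C@@H]1O[C@H]1c1ccc(OCOC)c(CC=C(C)C)c1 | intermediate
8 | 4-bromoresorcinol | Oc1ccc(Br)c(O)c1 | starting material
9 | 2-bromo-5-(methoxymethoxy)phenol | COCOc1ccc(Br)c(O)c1 | intermediate
10 | 3-chloro-3-methylbut-1-yne | CC(C)(Cl)C#C | starting material
11 | 1-bromo-4-(methoxymethoxy)-2-[(2-methylbut-3-yn-2-yl)oxy]benzene | COCOc1ccc(Br)c(OC(C)(C)C#C)c1 | intermediate
12 | 1-bromo-4-(methoxymethoxy)-2-[(2-methylbut-3-en-2-yl)oxy]benzene | COCOc1ccc(Br)c(OC(C)(C)C=C)c1 | intermediate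
13 | 6-bromo-3-(methoxymethoxy)-2-(3-methylbut-2-en-1-yl)cyclohexa-3,5-dien-1-one (Claisen dienone, C2 configuration undefined) | O=C1C(CC=C(C)C)C(OCOC)=CC=C1Br | intermediate
14 | 6-bromo-3-(methoxymethoxy)-2-(3-methylbut-2-en-1-yl)phenol | COCOc1ccc(Br)c(O)c1CC=C(C)C | intermediate
15 | (2R,3R)-3-[6-bromo-3-(methoxymethoxy)-2-(3-methylbut-2-en-1-yl)phenoxy]-2-hydroxy-N-methoxy-3-[4-(methoxymethoxy)-3-(3-methylbut-2-en-1-yl)phenyl]-N-methylpropanamide | CC(C)=CCc1cc([C@@H](Oc2c(Br)ccc(OCOC)c2CC=C(C)C)[C@@H](O)C(=O)N(C)OC)ccc1OCOC | intermediate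
16 | (2R,3R)-3-[6-bromo-3-(methoxymethoxy)-2-(3-methylbut-2-en-1-yl)phenoxy]-2-[(tert-butyldimethylsilyl)oxy]-N-methoxy-3-[4-(methoxymethoxy)-3-(3-methylbut-2-en-1-yl)phenyl]-N-methylpropanamide | CC(C)=CCc1cc([C@@H](Oc2c(Br)ccc(OCOC)c2CC=C(C)C)[C@@H](O[Si](C)(C)C(C)(C)C)C(=O)N(C)OC)ccc1OCOC | intermediate
17 | aryllithium from 16 (lithium in place of bromine, both stereocentres unchanged) | CC(C)=CCc1cc([C@@H](Oc2c([Li])ccc(OCOC)c2CC=C(C)C)[C@@H](O[Si](C)(C)C(C)(C)C)C(=O)N(C)OC)ccc1OCOC | intermediate
18 | lithium (2R,3R)-3-[(tert-butyldimethylsilyl)oxy]-4-[methoxy(methyl)amino]-7-(methoxymethoxy)-2-[4-(methoxymethoxy)-3-(3-methylbut-2-en-1-yl)phenyl]-8-(3-methylbut-2-en-1-yl)chroman-4-olate (C4 configuration undefined) | CC(C)=CCc1cc([C@H]2Oc3c(ccc(OCOC)c3CC=C(C)C)C(O[Li])(N(C)OC)[C@@H]2O[Si](C)(C)C(C)(C)C)ccc1OCOC | intermediate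
19 | (2R,3R)-3-[(tert-butyldimethylsilyl)oxy]-7-(methoxymethoxy)-2-[4-(methoxymethoxy)-3-(3-methylbut-2-en-1-yl)phenyl]-8-(3-methylbut-2-en-1-yl)chroman-4-one | CC(C)=CCc1cc([C@H]2Oc3c(ccc(OCOC)c3CC=C(C)C)C(=O)[C@@H]2O[Si](C)(C)C(C)(C)C)ccc1OCOC | intermediate
20 | 3-hydroxyglabrol, (2R,3R)-3,7-dihydroxy-2-[4-hydroxy-3-(3-methylbut-2-en-1-yl)phenyl]-8-(3-methylbut-2-en-1-yl)chroman-4-one | CC(C)=CCc1cc([C@H]2Oc3c(ccc(O)c3CC=C(C)C)C(=O)[C@@H]2O)ccc1O | target

**Step count**

Total: 12 steps. Longest linear sequence: 8 steps (steps 1–4 then 9–12; the ring A branch, steps 5–8 then 9–12, is equally long).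

**Steps most likely to fail**

Step 9. Substitution at the doubly ortho-substituted phenoxide oxygen may be so slow that ionisation of the p-alkoxybenzylic C–O bond (erosion of the inversion at C3) or attack at C2 competes. The fallback moves the etherification to the glycidol oxidation level. This removes the electron-withdrawing carboxamide from the electrophile and lets a titanium template direct the nucleophile to C3. Setting out from epoxy amide 7, i-Bu2AlH (THF, −78 °C) should give (2R,3S)-3-[4-(methoxymethoxy)-3-(3-methylbut-2-en-1-yl)phenyl]oxirane-2-carbaldehyde F1, which NaBH4 (MeOH, 0 °C) reduces to [(2S,3S)-3-[4-(methoxymethoxy)-3-(3-methylbut-2-en-1-yl)phenyl]oxiran-2-yl]methanol F2. Opening of the titanium-bound epoxy alkoxide with phenol 14 (Ti(O-iPr)4, toluene, rt → 50 °C), at C3 with inversion, would give (2S,3R)-3-[6-bromo-3-(methoxymethoxy)-2-(3-methylbut-2-en-1-yl)phenoxy]-3-[4-(methoxymethoxy)-3-(3-methylbut-2-en-1-yl)phenyl]propane-1,2-diol F3. Oxidation of the primary alcohol (TEMPO, PhI(OAc)2, MeCN–H2O) leads to (2R,3R)-3-[6-bromo-3-(methoxymethoxy)-2-(3-methylbut-2-en-1-yl)phenoxy]-2-hydroxy-3-[4-(methoxymethoxy)-3-(3-methylbut-2-en-1-yl)phenyl]propanoic acid F4. Coupling with N,O-dimethylhydroxylamine hydrochloride (EDC·HCl, HOBt, N-methylmorpholine, CH2Cl2) returns to the route at hydroxy amide 15.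

Step 11. Proton transfer to the aryllithium from the benzylic C–H beside O1 or from the amide α-C–H (followed by β-elimination), or direct attack of tert-butyllithium on the amide, may compete with ring closure. The fallback forms the same C4–C4a bond through a non-basic arylchromium species. Setting out from 16, i-Bu2AlH (THF, −78 °C) should give (2R,3R)-3-[6-bromo-3-(methoxymethoxy)-2-(3-methylbut-2-en-1-yl)phenoxy]-2-[(tert-butyldimethylsilyl)oxy]-3-[4-(methoxymethoxy)-3-(3-methylbut-2-en-1-yl)phenyl]propanal F5. Nozaki–Hiyama–Kishi cyclisation (CrCl2, NiCl2 (cat.), DMF, rt → 50 °C) would close ring C to (2R,3S)-3-[(tert-butyldimethylsilyl)oxy]-7-(methoxymethoxy)-2-[4-(methoxymethoxy)-3-(3-methylbut-2-en-1-yl)phenyl]-8-(3-methylbut-2-en-1-yl)chroman-4-ol F6, whose C4 epimers are both usable. Dess–Martin periodinane (CH2Cl2, NaHCO3) then oxidises the carbinol and rejoins the route at 19.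

Step 4. Conjugate addition of the samarium peroxide to the electron-rich, weakly electrophilic enamide may be slow, or the facial discrimination insufficient. The fallback uses the more electrophilic N-acylpyrrole as an ester surrogate, a substrate class for which this catalysis is well established. Setting out from aldehyde 4, Wittig olefination with 1-(1H-pyrrol-1-yl)-2-(triphenylphosphoranylidene)ethan-1-one (toluene, 90 °C) should give (E)-3-[4-(methoxymethoxy)-3-(3-methylbut-2-en-1-yl)phenyl]-1-(1H-pyrrol-1-yl)prop-2-en-1-one F7. Epoxidation (Sm(O-iPr)3, (S)-H8-BINOL, Ph3As=O, t-BuOOH, 4 Å MS, THF) would give [(2R,3S)-3-[4-(methoxymethoxy)-3-(3-methylbut-2-en-1-yl)phenyl]oxiran-2-yl](1H-pyrrol-1-yl)methanone F8. Displacement of pyrrole with the magnesium amide from N,O-dimethylhydroxylamine hydrochloride and i-PrMgCl (THF, −20 °C) returns to the route at epoxy amide 7.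

Further compounds
F1 | step 9 | (2R,3S)-3-[4-(methoxymethoxy)-3-(3-methylbut-2-en-1-yl)phenyl]oxirane-2-carbaldehyde | O=C[C@@H]1O[C@H]1c1ccc(OCOC)c(CC=C(C)C)c1
F2 | step 9 | [(2S,3S)-3-[4-(methoxymethoxy)-3-(3-methylbut-2-en-1-yl)phenyl]oxiran-2-yl]methanol | OC[C@@H]1O[C@H]1c1ccc(OCOC)c(CC=C(C)C)c1
F3 | step 9 | (2S,3R)-3-[6-bromo-3-(methoxymethoxy)-2-(3-methylbut-2-en-1-yl)phenoxy]-3-[4-(methoxymethoxy)-3-(3-methylbut-2-en-1-yl)phenyl]propane-1,2-diol | CC(C)=CCc1cc([C@@H](Oc2c(Br)ccc(OCOC)c2CC=C(C)C)[C@@H](O)CO)ccc1OCOC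
F4 | step 9 | (2R,3R)-3-[6-bromo-3-(methoxymethoxy)-2-(3-methylbut-2-en-1-yl)phenoxy]-2-hydroxy-3-[4-(methoxymethoxy)-3-(3-methylbut-2-en-1-yl)phenyl]propanoic acid | CC(C)=CCc1cc([C@@H](Oc2c(Br)ccc(OCOC)c2CC=C(C)C)[C@@H](O)C(=O)O)ccc1OCOC
F5 | step 11 | (2R,3R)-3-[6-bromo-3-(methoxymethoxy)-2-(3-methylbut-2-en-1-yl)phenoxy]-2-[(tert-butyldimethylsilyl)oxy]-3-[4-(methoxymethoxy)-3-(3-methylbut-2-en-1-yl)phenyl]propanal | CC(C)=CCc1cc([C@@H](Oc2c(Br)ccc(OCOC)c2CC=C(C)C)[C@@H](O[Si](C)(C)C(C)(C)C)C=O)ccc1OCOC
F6 | step 11 | (2R,3S)-3-[(tert-butyldimethylsilyl)oxy]-7-(methoxymethoxy)-2-[4-(methoxymethoxy)-3-(3-methylbut-2-en-1-yl)phenyl]-8-(3-methylbut-2-en-1-yl)chroman-4-ol (C4 epimers) | CC(C)=CCc1cc([C@H]2Oc3c(ccc(OCOC)c3CC=C(C)C)C(O)[C@@H]2O[Si](C)(C)C(C)(C)C)ccc1OCOC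
F7 | step 4 | (E)-3-[4-(methoxymethoxy)-3-(3-methylbut-2-en-1-yl)phenyl]-1-(1H-pyrrol-1-yl)prop-2-en-1-one | COCOc1ccc(/C=C/C(=O)n2cccc2)cc1CC=C(C)C
F8 | step 4 | [(2R,3S)-3-[4-(methoxymethoxy)-3-(3-methylbut-2-en-1-yl)phenyl]oxiran-2-yl](1H-pyrrol-1-yl)methanone | O=C([C@@H]1O[C@H]1c1ccc(OCOC)c(CC=C(C)C)c1)n1cccc1
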